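A direct plan would build the carbocycle first: a catalytic enantioselective Diels–Alder reaction of 2,5-dimethylfuran A1 with acrolein A2, then base-induced opening of the oxygen bridge, would give hydroxy dienal A3.
Directed epoxidation, palladium-catalysed isomerisation of the vinyl epoxide to the C6 ketone and enaminone formation would then prepare acylation with a crotonyl donor and acid closure of the pyran ring to propenyl ketol A4.
Esterification of A4 with a protected orsellinic acid derivative, cross-metathesis with (Z)-but-2-ene-1,4-diyl diacetate A5 and deprotection would finish.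
Weakest steps: (a) the furan–acrolein cycloaddition that sets C7, the only stereocentre: the adduct forms reversibly, and endo and exo adducts of one acrolein face open to antipodal products, so the enantiomeric purity would rest on an endo:exo ratio that is hard to secure.
(b) The epoxidation, epoxide isomerisation and enaminone masking: three operations that only move an oxygen atom and hide an enol, and form no bond of the skeleton.
(c) The cross-metathesis that exchanges CH3 for CH2OAc at the very end: a correction of the side chain on the complete polyene, next to two enol ethers and with an E/Z question.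

**Retrosynthetic overview**
Ring A is the pyran ring (O2, C1, C3, C4, C4a, C8a), ring B the carbocycle (C4a, C5, C6, C7, C8, C8a). The α-ketol C6(=O)–C7(OH)(CH3) of ring B is the retron of a crossed aldehyde–ketone benzoin: cutting C6–C7 leads to the achiral keto aldehyde 13, a (pyran-4-ylidene)acetaldehyde with a 2-oxopropyl group on C8a.
Ring A is therefore made first, as a 4-pyranone, from an acylketene (C3, C4, C4a and the complete acetoxypropenyl chain) and the enamine of pent-4-enal (C1, C8a, C8, C7 and the C7 methyl); C5 and C6 are added as acetylide (Meyer–Schuster), and the C7 ketone is unveiled from the allyl group (Wacker).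
Ring B closes last, in one carbene-catalysed step that forms C6–C7 and sets C7 by catalyst control; the orsellinate is then attached and the two phenols are freed.
No stereocentre depends on a cycloaddition topology, no oxygen is moved, and the side chain is complete from step 2.
Key step: step 6

Assumption: the exocyclic C4a=C5 bond of aldehydes 12 and 13 is a push–pull alkene that equilibrates between E and Z at room temperature (both are drawn as the Z isomer that the cyclisation needs), and the (5aS,10bR) antipode of the catalyst in step 6 is taken to be the one that attacks the Re face of the ketone; if the sense were opposite, the equally available (5aR,10bS) salt would be used.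

Step 1
Reactants: 1 2,2,6-trimethyl-4H-1,3-dioxin-4-one
Product: 2 diethyl [(2,2-dimethyl-4-oxo-4H-1,3-dioxin-6-yl)methyl]phosphonate
Conditions: LiN(i-Pr)2 (2.1 equiv), THF, −78 °C; ClP(O)(OEt)2 (1.0 equiv), −78 → 0 °C
Reagents that add atoms: diethyl chlorophosphate, CCOP(=O)(Cl)OCC
Why: The γ-lithiated dienolate of the dioxinone is phosphorylated at the exocyclic carbon to give the vinylogous β-keto phosphonate, the second equivalent of amide base converting any dienyl phosphate from O-attack into the same phosphonate by 1,3-phosphoryl shift and holding the product as its anion (C-phosphorylation of an extended enolate).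

Step 2
Reactants: 2 diethyl [(2,2-dimethyl-4-oxo-4H-1,3-dioxin-6-yl)methyl]phosphonate; 3 2-oxoethyl acetate
Product: 4 [(E)-3-(2,2-dimethyl-4-oxo-4H-1,3-dioxin-6-yl)prop-2-enyl] acetate
Conditions: KN(SiMe3)2 (1.05 equiv), THF, −78 °C; 3 (1.2 equiv), −78 → 0 °C
Reagents that add atoms: none
Why: Horner–Wadsworth–Emmons olefination of the stabilised phosphonate anion with the aldehyde gives the (E)-alkene through the more stable anti oxaphosphetane, and the weakly basic anion at low temperature spares the acetate and the enolisable aldehyde.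

Step 3
Reactants: 4 [(E)-3-(2,2-dimethyl-4-oxo-4H-1,3-dioxin-6-yl)prop-2-enyl] acetate; 5 pent-4-enal
Product: 9 [(E)-3-(4-oxo-5-prop-2-enyl-4H-pyran-2-yl)prop-2-enyl] acetate, via dienyl enamine 6 (not isolated), via acylketene 7 (not isolated), via morpholino dihydropyranone 8 (not isolated)
Conditions: 5 (1.5 equiv), morpholine (1.5 equiv), K2CO3, Et2O, 0 → 25 °C, filter, evaporate; then 4 added over 1 h to 6 in toluene, 110 °C; then AcOH (2 equiv), 25 °C
Reagents that add atoms: none
Why: Thermal loss of acetone from the dioxinone gives the acylketene, which the enamine intercepts through its nucleophilic β-carbon at the ketene carbon in a formal [4+2] cycloaddition (the enamine–acylketene route to 4-pyranones), and elimination of morpholine from the adduct gives the pyranone with the allyl group on C8a and the side chain on C3.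

Step 4
Reactants: 9 [(E)-3-(4-oxo-5-prop-2-enyl-4H-pyran-2-yl)prop-2-enyl] acetate; 10 ethynylmagnesium bromide
Product: 12 [(E)-3-[(4Z)-4-(2-oxoethylidene)-5-prop-2-enyl-4H-pyran-2-yl]prop-2-enyl] acetate, via ethynyl pyranol 11 (not isolated)
Conditions: CeCl3 (1.5 equiv), 10 (0.5 M in THF, 1.5 equiv), THF, −78 °C; 9, −78 → −40 °C; aq. NH4Cl; then TsOH·H2O (20 mol%), THF/H2O (10:1), 0 → 25 °C
Reagents that add atoms: water, O
Why: The cerium acetylide should add 1,2 to the pyranone carbonyl faster than to the acetate, and in acid the tertiary propargylic alcohol ionises to a 4-ethynylpyrylium ion that water captures at the alkyne terminus (Meyer–Schuster rearrangement; a Rupe path is excluded because the carbinol carbon has no adjacent C–H) to give the push–pull dienal.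

Step 5
Reactants: 12 [(E)-3-[(4Z)-4-(2-oxoethylidene)-5-prop-2-enyl-4H-pyran-2-yl]prop-2-enyl] acetate
Product: 13 [(E)-3-[(4Z)-4-(2-oxoethylidene)-5-(2-oxopropyl)-4H-pyran-2-yl]prop-2-enyl] acetate
Conditions: PdCl2 (10 mol%), Cu(OAc)2·H2O (20 mol%), O2 (1 atm), N,N-dimethylacetamide/H2O (7:1), 25 °C
Reagents that add atoms: water, O
Why: Tsuji–Wacker oxidation: hydroxypalladation of the only monosubstituted alkene at its internal carbon by divalent palladium turns the allyl group into the 2-oxopropyl group, and the acetate-buffered copper co-oxidant keeps the medium free of strong acid for the enol ethers, the aldehyde and the allylic acetate.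

Step 6
Reactants: 13 [(E)-3-[(4Z)-4-(2-oxoethylidene)-5-(2-oxopropyl)-4H-pyran-2-yl]prop-2-enyl] acetate
Product: 14 [(E)-3-[(7S)-7-hydroxy-7-methyl-6-oxo-7,8-dihydro-6H-isochromen-3-yl]prop-2-enyl] acetate
Conditions: (5aS,10bR)-2-(2,4,6-trimethylphenyl)-5a,10b-dihydro-4H,6H-indeno[2,1-b][1,2,4]triazolo[4,3-d][1,4]oxazin-2-ium chloride, C21H22ClN3O (15 mol%), i-Pr2NEt (15 mol%), toluene, 25 °C
Reagents that add atoms: none
Why: Proposed new method: the free carbene should add to the aldehyde carbon C6, proton transfer should give the enaminol (acyl-anion equivalent), its C6 should attack the pendant methyl ketone C7, and proton transfer with loss of the carbene should release the α-ketol; the closest known reaction type is the enantioselective carbene-catalysed intramolecular crossed aldehyde–ketone benzoin cyclisation of aryl aldehydes with a 3-oxobutyl side chain to 2-hydroxy-2-methyltetralones, which is extended here from an aryl aldehyde to a doubly vinylogous formate. Ring B closes by a 6-exo-trig attack that forms C6–C7 and is open only to the Z isomer of the labile C4a=C5 bond. C7, the only stereocentre, is set by the aminoindanyl backbone of the catalyst, which should shield one face of the ketone so that C6 adds to its Re face (priorities O > C8 > CH3) and gives 7S. The step needs acyl-anion reactivity at C6 and not homoenolate reactivity at C4a, and benzoin closure and not aldol closure of C8 onto C6 (which would lead on to a cyclopenta[c]pyran); C4a is fully substituted and cannot reach the ketone through a ring of reasonable size, the vinylogous formyl group is a poor aldol acceptor, and the catalytic amine base is too weak to enolise the ketone.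

Step 7
Reactants: 15 orsellinic acid (2,4-dihydroxy-6-methylbenzoic acid)
Product: 16 triethylsilyl 2,4-bis(triethylsilyloxy)-6-methylbenzoate
Conditions: Et3SiCl (3.6 equiv), imidazole (7 equiv), DMF, 25 °C
Reagents that add atoms: chlorotriethylsilane, CC[Si](Cl)(CC)CC
Why: Exhaustive silylation covers both phenols and the carboxylic acid, and the silyl ester serves in the next step as the direct precursor of the acid chloride.

Step 8
Reactants: 14 [(E)-3-[(7S)-7-hydroxy-7-methyl-6-oxo-7,8-dihydro-6H-isochromen-3-yl]prop-2-enyl] acetate; 16 triethylsilyl 2,4-bis(triethylsilyloxy)-6-methylbenzoate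
Product: 18 [(7S)-3-[(E)-3-acetyloxyprop-1-enyl]-7-methyl-6-oxo-7,8-dihydro-6H-isochromen-7-yl] 2,4-bis(triethylsilyloxy)-6-methylbenzoate, via aroyl chloride 17 (not isolated)
Conditions: 16 (1.5 equiv), (COCl)2 (1.6 equiv), DMF (cat.), CH2Cl2, 0 → 25 °C, evaporate; 14, LiN(SiMe3)2 (1.05 equiv), THF, −78 °C; then 17, −78 → 0 °C
Reagents that add atoms: none
Why: The chloroiminium salt from oxalyl chloride and DMF converts the silyl ester into the acid chloride without free HCl, and the lithium alkoxide of the tertiary α-ketol (its most acidic site) is acylated by this doubly ortho-substituted aroyl chloride where the neutral alcohol would not be, with no bond to C7 broken and its configuration kept.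

Step 9
Reactants: 18 [(7S)-3-[(E)-3-acetyloxyprop-1-enyl]-7-methyl-6-oxo-7,8-dihydro-6H-isochromen-7-yl] 2,4-bis(triethylsilyloxy)-6-methylbenzoate
Product: 19 [(7S)-3-[(E)-3-acetyloxyprop-1-enyl]-7-methyl-6-oxo-7,8-dihydro-6H-isochromen-7-yl] 2,4-dihydroxy-6-methylbenzoate (target)
Conditions: HF·pyridine, pyridine, THF, 0 °C
Reagents that add atoms: none
Why: Buffered fluoride cleaves the two aryl triethylsilyl ethers, the most labile silyl ethers in the molecule, and should leave the allylic acetate, the hindered benzoate, C7 and the pyranylidene ketone untouched.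

**Compound list**
1 | 2,2,6-trimethyl-4H-1,3-dioxin-4-one | CC1=CC(=O)OC(C)(C)O1 | starting material
2 | diethyl [(2,2-dimethyl-4-oxo-4H-1,3-dioxin-6-yl)methyl]phosphonate | CCOP(=O)(CC1=CC(=O)OC(C)(C)O1)OCC | intermediate
3 | 2-oxoethyl acetate | CC(=O)OCC=O | starting material
4 | [(E)-3-(2,2-dimethyl-4-oxo-4H-1,3-dioxin-6-yl)prop-2-enyl] acetate | CC(=O)OC/C=C/C1=CC(=O)OC(C)(C)O1 | intermediate
5 | pent-4-enal | C=CCCC=O | starting material
6 | 4-[(1E)-penta-1,4-dienyl]morpholine | C=CC/C=C/N1CCOCC1 | intermediate (not isolated)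
7 | [(E)-4,6-dioxohexa-2,5-dienyl] acetate (acylketene) | CC(=O)OC/C=C/C(=O)C=C=O | intermediate (not isolated)
8 | [(E)-3-(2-morpholin-4-yl-4-oxo-3-prop-2-enyl-2,3-dihydropyran-6-yl)prop-2-enyl] acetate (mixture of diastereomers) | C=CCC1C(N2CCOCC2)OC(/C=C/COC(C)=O)=CC1=O | intermediate (not isolated)
9 | [(E)-3-(4-oxo-5-prop-2-enyl-4H-pyran-2-yl)prop-2-enyl] acetate | C=CCC1=COC(/C=C/COC(C)=O)=CC1=O | intermediate
10 | ethynylmagnesium bromide | C#C[Mg]Br | starting material
11 | [(E)-3-(4-ethynyl-4-hydroxy-5-prop-2-enyl-4H-pyran-2-yl)prop-2-enyl] acetate (racemic) | C=CCC1=COC(/C=C/COC(C)=O)=CC1(O)C#C | intermediate (not isolated)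
12 | [(E)-3-[(4Z)-4-(2-oxoethylidene)-5-prop-2-enyl-4H-pyran-2-yl]prop-2-enyl] acetate | O=C/C=C1\C(CC=C)=COC(/C=C/COC(C)=O)=C1 | intermediate
13 | [(E)-3-[(4Z)-4-(2-oxoethylidene)-5-(2-oxopropyl)-4H-pyran-2-yl]prop-2-enyl] acetate | O=C/C=C1\C(CC(C)=O)=COC(/C=C/COC(C)=O)=C1 | intermediate
14 | [(E)-3-[(7S)-7-hydroxy-7-methyl-6-oxo-7,8-dihydro-6H-isochromen-3-yl]prop-2-enyl] acetate | CC(=O)OC/C=C/C1=CC2=CC(=O)[C@@](C)(O)CC2=CO1 | intermediate
15 | orsellinic acid (2,4-dihydroxy-6-methylbenzoic acid) | Cc1cc(O)cc(O)c1C(=O)O | starting material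
16 | triethylsilyl 2,4-bis(triethylsilyloxy)-6-methylbenzoate | Cc1cc(O[Si](CC)(CC)CC)cc(O[Si](CC)(CC)CC)c1C(=O)O[Si](CC)(CC)CC | intermediate
17 | 2,4-bis(triethylsilyloxy)-6-methylbenzoyl chloride | Cc1cc(O[Si](CC)(CC)CC)cc(O[Si](CC)(CC)CC)c1C(Cl)=O | intermediate (not isolated)
18 | [(7S)-3-[(E)-3-acetyloxyprop-1-enyl]-7-methyl-6-oxo-7,8-dihydro-6H-isochromen-7-yl] 2,4-bis(triethylsilyloxy)-6-methylbenzoate | CC(=O)OC/C=C/C1=CC2=CC(=O)[C@@](C)(OC(=O)c3c(C)cc(O[Si](CC)(CC)CC)cc3O[Si](CC)(CC)CC)CC2=CO1 | intermediate
19 | [(7S)-3-[(E)-3-acetyloxyprop-1-enyl]-7-methyl-6-oxo-7,8-dihydro-6H-isochromen-7-yl] 2,4-dihydroxy-6-methylbenzoate | CC(=O)OC/C=C/C1=CC2=CC(=O)[C@@](C)(OC(=O)c3c(C)cc(O)cc3O)CC2=CO1 | target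

**Step count and risks**
Total: 9 steps. Longest linear sequence: 8 steps (steps 1, 2, 3, 4, 5, 6, 8, 9).

Steps most likely to fail:

1. Step 6 (carbene-catalysed benzoin closure, the proposed extension). What may go wrong: slow or no formation of the enaminol from the donor-substituted aldehyde, aldol closure of C8 onto C6 in competition with the benzoin closure, or low facial selectivity at the ketone. Fallback (known chemistry; sets out from 4, comes back at 14): ring B would be closed by an aldol condensation at C4a=C5, with C7 taken from (R)-lactic acid. (R)-Lactic acid and pivalaldehyde (TsOH, pentane, azeotropic removal of water) would give (2R,5R)-2-tert-butyl-5-methyl-1,3-dioxolan-4-one F1. Its lithium enolate (LiN(i-Pr)2, THF, −78 °C) would be alkylated by propargyl bromide on the face opposite to the tert-butyl group, with self-regeneration of the stereocentre, to give (2R,5S)-2-tert-butyl-5-methyl-5-prop-2-ynyl-1,3-dioxolan-4-one F2. CH3Li (1.05 equiv, THF, −78 °C) would open the dioxolanone to (3S)-3-hydroxy-3-methylhex-5-yn-2-one F3 with loss of pivalaldehyde, and Et3SiOTf with 2,6-lutidine would give (3S)-3-methyl-3-(triethylsilyloxy)hex-5-yn-2-one F4. Hydroboration of the alkyne with (c-C6H11)2BH and oxidation with NaBO3·4H2O would give (4S)-4-methyl-5-oxo-4-(triethylsilyloxy)hexanal F5. Its morpholine enamine and dioxinone 4, under the conditions of step 3, would give [(E)-3-[5-[(2S)-2-methyl-3-oxo-2-(triethylsilyloxy)butyl]-4-oxopyran-2-yl]prop-2-enyl] acetate F6. Intramolecular aldol condensation of the methyl ketone onto the pyranone carbonyl (pyrrolidine, AcOH, toluene, 60 °C) would give [(E)-3-[(7S)-7-methyl-6-oxo-7-(triethylsilyloxy)-7,8-dihydro-6H-isochromen-3-yl]prop-2-enyl] acetate F7, and HF·pyridine would free 14.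

2. Step 4 (acetylide addition and Meyer–Schuster rearrangement). What may go wrong: attack of the acetylide on the acetate or at C1 of the pyranone, or ring opening of the pyrylium ion by water before the alkyne is hydrated. Fallback (sets out from 2, comes back at 12): the ester would be kept out of the organometallic step and introduced after it. Olefination of 2 with (tert-butyldimethylsilyloxy)acetaldehyde as in step 2 would give 6-[(E)-3-(tert-butyldimethylsilyloxy)prop-1-enyl]-2,2-dimethyl-4H-1,3-dioxin-4-one F8. The annulation of step 3 would give 2-[(E)-3-(tert-butyldimethylsilyloxy)prop-1-enyl]-5-prop-2-enyl-4H-pyran-4-one F9. Addition of 10 (THF, −40 °C) and brief acid treatment would give (2Z)-2-[2-[(E)-3-(tert-butyldimethylsilyloxy)prop-1-enyl]-5-prop-2-enyl-4H-pyran-4-ylidene]acetaldehyde F10. Et3N·3HF would give (2Z)-2-[2-[(E)-3-hydroxyprop-1-enyl]-5-prop-2-enyl-4H-pyran-4-ylidene]acetaldehyde F11, and Ac2O with pyridine would give 12.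

3. Step 8 (acylation of the tertiary α-ketol). What may go wrong: slow acylation of the hindered tertiary alkoxide, transfer of a triethylsilyl group from the ortho silyl ether to the alkoxide, or base-induced α-ketol rearrangement. Fallback (sets out from 14 and 15, comes back at 19): the acyl group would be transferred from a cyclic acylal that has no silyl group next to the carbonyl. Orsellinic acid 15 with acetone, (CF3CO)2O and CF3CO2H would give 7-hydroxy-2,2,5-trimethyl-4H-1,3-benzodioxin-4-one F12, and t-BuMe2SiCl with imidazole would give 7-(tert-butyldimethylsilyloxy)-2,2,5-trimethyl-4H-1,3-benzodioxin-4-one F13. The sodium alkoxide of 14 (NaN(SiMe3)2, THF, 0 °C) would open F13 at its carbonyl group with loss of acetone to give [(7S)-3-[(E)-3-acetyloxyprop-1-enyl]-7-methyl-6-oxo-7,8-dihydro-6H-isochromen-7-yl] 4-(tert-butyldimethylsilyloxy)-2-hydroxy-6-methylbenzoate F14, and HF·pyridine would give 19.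

**Further compounds**
F1 | step 6 | (2R,5R)-2-tert-butyl-5-methyl-1,3-dioxolan-4-one | C[C@H]1O[C@@H](C(C)(C)C)OC1=O
F2 | step 6 | (2R,5S)-2-tert-butyl-5-methyl-5-prop-2-ynyl-1,3-dioxolan-4-one | C[C@@]1(CC#C)O[C@@H](C(C)(C)C)OC1=O
F3 | step 6 | (3S)-3-hydroxy-3-methylhex-5-yn-2-one | CC(=O)[C@@](C)(O)CC#C
F4 | step 6 | (3S)-3-methyl-3-(triethylsilyloxy)hex-5-yn-2-one | CC(=O)[C@@](C)(O[Si](CC)(CC)CC)CC#C
F5 | step 6 | (4S)-4-methyl-5-oxo-4-(triethylsilyloxy)hexanal | CC(=O)[C@@](C)(O[Si](CC)(CC)CC)CCC=O
F6 | step 6 | [(E)-3-[5-[(2S)-2-methyl-3-oxo-2-(triethylsilyloxy)butyl]-4-oxopyran-2-yl]prop-2-enyl] acetate | CC(=O)OC/C=C/C1=CC(=O)C(C[C@](C)(O[Si](CC)(CC)CC)C(C)=O)=CO1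
F7 | step 6 | [(E)-3-[(7S)-7-methyl-6-oxo-7-(triethylsilyloxy)-7,8-dihydro-6H-isochromen-3-yl]prop-2-enyl] acetate | CC(=O)OC/C=C/C1=CC2=CC(=O)[C@@](C)(O[Si](CC)(CC)CC)CC2=CO1
F8 | step 4 | 6-[(E)-3-(tert-butyldimethylsilyloxy)prop-1-enyl]-2,2-dimethyl-4H-1,3-dioxin-4-one | CC1(C)OC(/C=C/CO[Si](C)(C)C(C)(C)C)=CC(=O)O1
F9 | step 4 | 2-[(E)-3-(tert-butyldimethylsilyloxy)prop-1-enyl]-5-prop-2-enyl-4H-pyran-4-one | C=CCC1=COC(/C=C/CO[Si](C)(C)C(C)(C)C)=CC1=O
F10 | step 4 | (2Z)-2-[2-[(E)-3-(tert-butyldimethylsilyloxy)prop-1-enyl]-5-prop-2-enyl-4H-pyran-4-ylidene]acetaldehyde | O=C/C=C1\C(CC=C)=COC(/C=C/CO[Si](C)(C)C(C)(C)C)=C1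
F11 | step 4 | (2Z)-2-[2-[(E)-3-hydroxyprop-1-enyl]-5-prop-2-enyl-4H-pyran-4-ylidene]acetaldehyde | O=C/C=C1\C(CC=C)=COC(/C=C/CO)=C1
F12 | step 8 | 7-hydroxy-2,2,5-trimethyl-4H-1,3-benzodioxin-4-one | Cc1cc(O)cc2OC(C)(C)OC(=O)c12
F13 | step 8 | 7-(tert-butyldimethylsilyloxy)-2,2,5-trimethyl-4H-1,3-benzodioxin-4-one | Cc1cc(O[Si](C)(C)C(C)(C)C)cc2OC(C)(C)OC(=O)c12
F14 | step 8 | [(7S)-3-[(E)-3-acetyloxyprop-1-enyl]-7-methyl-6-oxo-7,8-dihydro-6H-isochromen-7-yl] 4-(tert-butyldimethylsilyloxy)-2-hydroxy-6-methylbenzoate | CC(=O)OC/C=C/C1=CC2=CC(=O)[C@@](C)(OC(=O)c3c(C)cc(O[Si](C)(C)C(C)(C)C)cc3O)CC2=CO1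
A1 | direct plan | 2,5-dimethylfuran | Cc1ccc(C)o1
A2 | direct plan | acrolein (prop-2-enal) | C=CC=O
A3 | direct plan | (5S)-5-hydroxy-2,5-dimethylcyclohexa-1,3-diene-1-carbaldehyde | C[C@@]1(O)C=CC(C)=C(C=O)C1
A4 | direct plan | (7S)-7-hydroxy-7-methyl-3-[(E)-prop-1-enyl]-7,8-dihydro-6H-isochromen-6-one | C/C=C/C1=CC2=CC(=O)[C@@](C)(O)CC2=CO1
A5 | direct plan | (Z)-but-2-ene-1,4-diyl diacetate | CC(=O)OC/C=C\COC(C)=O
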